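E is the species to watch when these flasks are repeated. Its final amount has to be reckoned from the earlier runs below.

| flask | L | Z | D | temperature | remark | time |
|---|---|---|---|---|---|---|
| summer | 10 mM | 36 mM | 3 mM | 15 °C | run made earlier |  |
| winter | 15 mM | 36 mM | 3 mM | 42 °C | run made earlier |  |
| north-east | 20 mM | 36.0 mM | 3.0 mM | 20 °C |  | 25 min |
| north | 20 mM | 36.0 mM | 3.0 mM | 65 °C |  | 25 min |
| north-west | 20 mM | 36.0 mM | 3.0 mM | 35 °C |  | 25 min |
| west | 20 mM | 36.0 mM | 3.0 mM | 50 °C |  | 25 min |

- summer (time / min: E / %): 2.00: 24.8; 4.00: 40.6; 8.00: 61.5; 12.0: 71.6; 25.0: 85.5
- winter (time / min: E / %): 1.50: 44.4; 3.00: 53.8; 5.00: 58.9; 6.00: 58.4; 8.00: 60.1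

(each reading ± 1 percentage point)



- the best flask by amount of E, in percent of the L charged; "all alike" if 1.5 percentage points covers them all (north-east / north / north-west / west / all alike)
- amount of E at the end, in percent of the L charged, north-east
- amount of E at the end, in percent of the L charged, north
- amount of E at the end, in percent of the L charged, north-west
- amount of E at the end, in percent of the L charged, west

The winter run stands near 60.1% of its L, which is 9.01 mM, and the summer run reaches 8.55 mM at its last reading.

We assume that something caps E, and two extreme flasks can then be solved in the head. If the charge of L is small against the cap, E equals the charge. If the charge is large against the cap, E stands at the cap. We join the two ends in the simplest way: the reciprocal of final E is the reciprocal of the charge plus the reciprocal of the cap, so in this join E lies below both.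

Solved backwards, the join gives 22.6 mM from the winter run and 59.0 mM from the summer run. These are readings and carry their scatter, and the summer curve was still climbing at its last reading. A straight line through their logarithms against temperature gives 49.4 mM at 20 °C and 9.98 mM at 65 °C. The latter is our ceiling for north, the concentration of E that this join approaches as the charge of L grows large.

With 20 mM charged, our reckoning gives 71.2% in north-east, 59.2% in north-west, 46.0% in west and 33.3% in north, so north-east comes out highest. In north-east, the coolest flask, E should be watched for still rising at the end.

The forecast also picks north-east, with 83%, 68%, 50% and 36% in the same order of flasks. Its ground is “The ceiling falls with temperature, so the coolest flask wins.” Our figure for north-east stands lower than its figure, and so does our figure for north-west.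

The flasks give 68.2% in north-east, 57.5% in north-west, 46.2% in west and 35.8% in north, so north-east is highest.

    L + Z + D → D + E (k = 64.0 M⁻² s⁻¹, Ea = 39.0 kJ mol⁻¹)
    Z → X (k = 7.90 × 10⁻⁶ s⁻¹, Ea = 99.0 kJ mol⁻¹)
    L + E → G (k = 0.200 M⁻¹ s⁻¹, Ea = 67.0 kJ mol⁻¹)
    (constants at 35 °C)

In north, at 0.305 min, E is made 2.07 times as fast as it is used up, each step taken net, and at that moment L has a half-life of 1.1 min by the consecutive side reaction with E, against a half-life of Z of 47 min by its passing into X. The ceiling of 9.98 mM put north at 33.3%, and the flask gives 35.8%. For the neighbour of north charged with 34 mM of L, the same ceiling gives 22.7%, and that flask gives 19.9%.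

The readings come from a simulation with constants of no real substance, noise included.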